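No L.X can exist before J has released its X, and what is released must then be held.

    D ⇌ L (K1 = 1.21, k1 = 3.86 h⁻¹, Ea1 = 109 kJ mol⁻¹, ΔH1 = 15.0 kJ mol⁻¹)
    J → X (k2 = 0.227 h⁻¹, Ea2 = 116 kJ mol⁻¹)
    L + X ⇌ L.X (K3 = 250 M⁻¹, k3 = 229 M⁻¹ h⁻¹, Ea3 = 64.0 kJ mol⁻¹, ΔH3 = −34.0 kJ mol⁻¹)
    2 X → X2 (k4 = 141 M⁻¹ h⁻¹, Ea4 = 55.0 kJ mol⁻¹)
    L + Z → L.Z (k5 = 17.4 M⁻¹ h⁻¹, Ea5 = 74.0 kJ mol⁻¹)
    (constants at 90 °C)

| flask | D | J | Z | temperature | time |
|---|---|---|---|---|---|
| west | 13 mM | 1.50 equiv | 0.260 mM | 120 °C | 25 h |
| south | 13 mM | 1.50 equiv | 0.260 mM | 90 °C | 25 h |
| south-west | 13 mM | 1.50 equiv | 0.260 mM | 60 °C | 25 h |
| north-west | 13 mM | 1.50 equiv | 0.260 mM | 150 °C | 25 h |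

- a step written with two of one species runs at k times the square of its concentration and takes two of it each time
- all constants are for 90 °C and move with temperature by the activation energies and enthalpies

* which flask leads in amount of L.X, in percent of the D charged ("all alike" within 1.5 percentage points) (west / south / south-west / north-west / all alike)
* how much L.X is there at the end, in percent of the D charged: west
* how much L.X is there at the end, in percent of the D charged: south
* how much L.X is there at the end, in percent of the D charged: south-west
* how much L.X is there at the end, in percent of the D charged: north-west

The step joining L and X does the holding. In south-west its constant 689 M⁻¹ times the charge 13 mM gives 8.96. This product is the ratio of L.X to X at balance if the whole charge stood as L, and we call it the hold number; with a fraction of the charge standing as L, the ratio is that fraction of it. Other constants follow from the shift of this K away from 250 M⁻¹: each moves by that shift raised to its own energy over −34.0 kJ mol⁻¹.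

In south-west the release of X from J slows to 0.00714 h⁻¹, so in 25 h J gives X worth 24.5% of the D charge. D and L relax with a half-life of 2.02 h, shorter than the time, so we keep them balanced. Their constant 0.774 then puts 43.6% of the free material as L. A first round gives L.X at 19.5%. Putting that back lowers L to 35.1% and L.X to 18.6%.

The joining is not instant, though. Its constant falls to 34.0 M⁻¹ h⁻¹, and with L nearly constant X is taken up pseudo-first-order, so forward and return together give a relaxation time of 4.85 h. X arrives at a nearly steady rate, so L.X trails by that time, which leaves 15.0%.

The weak link is that X has gone nowhere else so far. Our reckoning so far leaves free X near 9.53% at the end. We expect it to rise steeply until the joining catches up, over about 4.85 h, and more slowly afterwards, so as a rough choice we take its square to average 0.5 of the final value. With 27.3 M⁻¹ h⁻¹, the turning of two X into X2 then takes 8.06% of the charge. Scaling by what remains puts L.X at 10.1% and leaves free X at 6.39%, well below the value we started from. Going round once more with that lower X, the loss is 3.63%, and we commit to 12.8% for south-west, as a rough figure.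

North-west needs a different use of the same number. There the constant is 50.6 M⁻¹, the hold number 0.658, and L stands at 71.0%, so the ratio is 0.467. J has a half-life of 0.789 min, so X is released early and then runs down through free X alone. Free X falls as 1.47 over twice its constant, 1870 M⁻¹ h⁻¹, times time and charge, and L.X is 0.467 of that: 0.0565%. We therefore put south-west far above north-west and leave south and west, which lie between them in temperature, unreckoned.

The forecast, holding that “L.X is a reversible reservoir”, gives 13.2% in south-west, above our figure, 7.1% in south, 0.45% in west and 0.055% in north-west, with south-west leading. The flasks give 12.9% in south-west, 7.71% in south, 0.440% in west and 0.0550% in north-west, so south-west leads.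

The return of L.X to L + X is the main reason north-west ends so low: with that return struck out, north-west ends at 86.0% instead of 0.0550%. In north-west the read ratio of L.X to X is 0.458, against 0.458 from the hold number and the L present. In south-west at 25.0 h the read ratio is 1.90 against 3.31, still short of balance. South-west read at 2.5 d stands at 2.63 against 2.96, with L.X at 22.9%.

The rate constants were chosen freely.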